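**Retrosynthetic overview**

1. The target is the C8 formate of 8α-hydroxylabdan-15-oic acid. The last operations are O-formylation, desilylation, hydrogenation, and a Wittig union (C11=C12) of a decalin aldehyde with a chiral-pool C12–C15 ylide that carries C13.
2. The decalin aldehyde is disconnected at C5–C10 and C8–C9, which leads back to one intramolecular Diels–Alder reaction of an acyclic, achiral (2E,8E,10Z)-trienal.
3. Enabling feature: in ring B, C8 (O and CH3), C9 (bearing C11), the quaternary C10 (CH3) and C5 stand in a row. Ring B with a C6=C7 bond is therefore the adduct of the 1-silyloxy-1-methyl diene C5=C6–C7=C8 and the enal C9=C10 (C11 = CHO), and C1–C2–C3–C4 (C4 with the gem-dimethyl group) is the four-carbon tether.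
4. Ring order: the triene has no ring. In the cycloaddition the cyclohexene (ring B) arises and the ring-fusion bond C5–C10 closes the carbocycle C10–C1–C2–C3–C4–C5 (ring A). No ring is formed afterwards, and C5, C8, C9 and C10 are all set in this step.
5. The triene is assembled by Julia–Kocienski olefination (C5=C6), B-alkyl Suzuki coupling (C1–C10) and (Z)-selective silyl dienol ether formation (C7=C8).

Key step: step 10

Remark: the sense of induction of the oxazaborolidinium catalyst in step 10 is to be assigned from its usual pre-transition-state model; the catalyst enantiomer that exposes the C9 si face of the enal is the one used.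

**Route**

Step 1
Reactants: 1 2-(2-bromoethyl)-2-methyl-1,3-dioxolane; 2 1-phenyl-1H-tetrazole-5-thiol
Product: 3 5-{[2-(2-methyl-1,3-dioxolan-2-yl)ethyl]sulfanyl}-1-phenyl-1H-tetrazole
Conditions: K2CO3, DMF, 50 °C
Reagents that add atoms: none
Why: SN2 S-alkylation of the acidic heteroaryl thiol by the primary bromide under carbonate base, to which the ketal is inert.

Step 2
Reactants: 3 5-{[2-(2-methyl-1,3-dioxolan-2-yl)ethyl]sulfanyl}-1-phenyl-1H-tetrazole
Product: 4 5-{[2-(2-methyl-1,3-dioxolan-2-yl)ethyl]sulfonyl}-1-phenyl-1H-tetrazole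
Conditions: 30% aq. H2O2, (NH4)6Mo7O24·4H2O (cat.), EtOH, 0 °C → rt
Reagents that add atoms: hydrogen peroxide, OO
Why: Molybdate-catalysed peroxide oxidation of a sulfide to the sulfone, the usual access to Julia–Kocienski reagents, under conditions too weakly acidic to open the dioxolane.

Step 3
Reactants: 4 5-{[2-(2-methyl-1,3-dioxolan-2-yl)ethyl]sulfonyl}-1-phenyl-1H-tetrazole; 5 2,2-dimethylpent-4-enal
Product: 7 2-[(2E)-4,4-dimethylhepta-2,6-dien-1-yl]-2-methyl-1,3-dioxolane, via potassium sulfonyl carbanion 6 (not isolated)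
Conditions: KN(SiMe3)2, 1,2-dimethoxyethane, −60 °C; then 5, −60 °C → rt
Reagents that add atoms: none
Why: Julia–Kocienski olefination of a non-enolisable α-quaternary aldehyde, where the potassium counter-ion in a polar ether and the bulky aldehyde should favour the (E)-alkene (C5=C6).

Step 4
Reactants: 8 methyl 3-oxobutanoate
Product: 9 methyl (2E)-3-{[(trifluoromethyl)sulfonyl]oxy}but-2-enoate
Conditions: Tf2O, aq. Me4NOH, toluene, 5 °C
Reagents that add atoms: trifluoromethanesulfonic anhydride, O=S(=O)(OS(=O)(=O)C(F)(F)F)C(F)(F)F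
Why: Stereoselective enol triflation of a β-keto ester, in which the non-chelating tetramethylammonium enolate is O-sulfonylated to the (E)-isomer (triflate trans to the ester).

Step 5
Reactants: 7 2-[(2E)-4,4-dimethylhepta-2,6-dien-1-yl]-2-methyl-1,3-dioxolane; 9 methyl (2E)-3-{[(trifluoromethyl)sulfonyl]oxy}but-2-enoate
Product: 11 methyl (2E,8E)-3,7,7-trimethyl-10-(2-methyl-1,3-dioxolan-2-yl)deca-2,8-dienoate, via B-alkyl-9-borabicyclo[3.3.1]nonane 10 (not isolated)
Conditions: 9-borabicyclo[3.3.1]nonane, THF, 0 °C → rt; then 9, Pd(dppf)Cl2 (5 mol%), AsPh3, 3 M aq. K3PO4, DMF, rt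
Reagents that add atoms: none
Why: Anti-Markovnikov hydroboration of the monosubstituted alkene (the hindered internal alkene is left) followed by B-alkyl Suzuki–Miyaura coupling with retention of the triflate geometry, which fixes the (E)-trisubstituted C9=C10 bond.

Step 6
Reactants: 11 methyl (2E,8E)-3,7,7-trimethyl-10-(2-methyl-1,3-dioxolan-2-yl)deca-2,8-dienoate
Product: 12 methyl (2E,8E)-3,7,7-trimethyl-11-oxododeca-2,8-dienoate
Conditions: 1 M aq. HCl, THF, 0 °C
Reagents that add atoms: water, O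
Why: Acid-catalysed ketal hydrolysis at low temperature should free the methyl ketone without moving the β,γ-double bond into conjugation.

Step 7
Reactants: 12 methyl (2E,8E)-3,7,7-trimethyl-11-oxododeca-2,8-dienoate
Product: 13 methyl (2E,8E,10Z)-11-{[tert-butyl(dimethyl)silyl]oxy}-3,7,7-trimethyldodeca-2,8,10-trienoate
Conditions: TBSOTf, Et3N, CH2Cl2, −78 → 0 °C
Reagents that add atoms: tert-butyldimethylsilyl trifluoromethanesulfonate, CC(C)(C)[Si](C)(C)OS(=O)(=O)C(F)(F)F
Why: Soft enolisation removes the doubly activated C7–H between carbonyl and alkene to give the conjugated dienol ether, and the (Z)-geometry (C6 cis to O) is expected, as for benzyl methyl ketone enolates, because the alkenyl group avoids A(1,3) strain with the C8 methyl group.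

Step 8
Reactants: 13 methyl (2E,8E,10Z)-11-{[tert-butyl(dimethyl)silyl]oxy}-3,7,7-trimethyldodeca-2,8,10-trienoate
Product: 14 (2E,8E,10Z)-11-{[tert-butyl(dimethyl)silyl]oxy}-3,7,7-trimethyldodeca-2,8,10-trien-1-ol
Conditions: i-Bu2AlH (2.5 equiv), CH2Cl2, −78 °C; aq. potassium sodium tartrate
Reagents that add atoms: none
Why: 1,2-Reduction of the enoate by the aluminium hydride with a neutral tartrate work-up that the silyl dienol ether should tolerate.

Step 9
Reactants: 14 (2E,8E,10Z)-11-{[tert-butyl(dimethyl)silyl]oxy}-3,7,7-trimethyldodeca-2,8,10-trien-1-ol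
Product: 15 (2E,8E,10Z)-11-{[tert-butyl(dimethyl)silyl]oxy}-3,7,7-trimethyldodeca-2,8,10-trienal
Conditions: activated MnO2, CH2Cl2, rt
Reagents that add atoms: none
Why: Chemoselective heterogeneous oxidation of the allylic alcohol to the (E)-enal under neutral conditions that keep the acid-labile dienol ether.

Step 10
Reactants: 15 (2E,8E,10Z)-11-{[tert-butyl(dimethyl)silyl]oxy}-3,7,7-trimethyldodeca-2,8,10-trienal
Product: 16 (1R,2R,4aS,8aS)-2-{[tert-butyl(dimethyl)silyl]oxy}-2,5,5,8a-tetramethyl-1,2,4a,5,6,7,8,8a-octahydronaphthalene-1-carbaldehyde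
Conditions: 20 mol% 3,3-diphenyl-1-(2-methylphenyl)tetrahydro-1H,3H-pyrrolo[1,2-c][1,3,2]oxazaborole (as the single enantiomer that furnishes 16) activated with (CF3SO2)2NH, CH2Cl2 (0.02 M), −78 → −20 °C
Reagents that add atoms: none
Why: Coordination of the cationic oxazaborolidine to the aldehyde lowers the LUMO of the C9=C10 enal, which undergoes a concerted, asynchronous normal-demand [4+2] cycloaddition with the electron-rich silyloxy diene C5=C6–C7=C8 held by the C1–C4 tether. The closest known reaction type is the chiral-oxazaborolidinium-catalysed intramolecular Diels–Alder reaction of trienals, a special case of the Lewis-acid-promoted type 1 cyclisation of 1,7,9-decatrienes with a terminally activated dienophile. Ring A is closed by the C5–C10 bond as the six-membered tether ring (fused mode, chair-like tether lying exo), and ring B is the new cyclohexene completed by the C8–C9 bond. Suprafacial addition carries the (E)-enal geometry into the cis relation of the C10 methyl and C11, and the (8E,10Z)-diene geometry into the cis relation of H5 and the C8 oxygen; the endo formyl group puts the C10 methyl cis to C4, which gives the trans ring fusion; the absolute configuration comes from the catalyst, which shields one face of the s-trans enal. The step needs endo over exo selectivity (Lewis-acid coordination and the anti four-carbon tether), fused over bridged regiochemistry (tether length, matched by the polarity of nucleophilic C5 and electrophilic C10) and cycloaddition over Mukaiyama-type or hetero-Diels–Alder pathways (intramolecularity at high dilution and low temperature).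

Step 11
Reactants: 17 (4R)-4-methyldihydrofuran-2(3H)-one
Product: 18 [(2R)-3-carboxy-2-methylpropyl](triphenyl)phosphonium bromide
Conditions: Ph3P·HBr, neat, 170 °C
Reagents that add atoms: triphenylphosphine hydrobromide, [Br-].[PH+](c1ccccc1)(c1ccccc1)c1ccccc1
Why: Acid-promoted SN2 opening of the γ-lactone at its O–CH2 carbon by triphenylphosphine, as known for γ-butyrolactone, which does not touch the C13 stereocentre.

Step 12
Reactants: 16 (1R,2R,4aS,8aS)-2-{[tert-butyl(dimethyl)silyl]oxy}-2,5,5,8a-tetramethyl-1,2,4a,5,6,7,8,8a-octahydronaphthalene-1-carbaldehyde; 18 [(2R)-3-carboxy-2-methylpropyl](triphenyl)phosphonium bromide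
Product: 20 (3R,4Z)-5-[(1R,2R,4aS,8aS)-2-{[tert-butyl(dimethyl)silyl]oxy}-2,5,5,8a-tetramethyl-1,2,4a,5,6,7,8,8a-octahydronaphthalen-1-yl]-3-methylpent-4-enoic acid, via sodium ylide carboxylate 19 (not isolated)
Conditions: 18, NaN(SiMe3)2 (2 equiv per 18), THF, 0 °C; then 16, −78 °C → rt; aq. HCl to pH 4
Reagents that add atoms: none
Why: Wittig olefination in which the non-stabilised ylide should add to the aldehyde faster than it deprotonates C9, whose equatorial formyl configuration is in any case the stable one, and the alkene geometry is of no consequence.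

Step 13
Reactants: 20 (3R,4Z)-5-[(1R,2R,4aS,8aS)-2-{[tert-butyl(dimethyl)silyl]oxy}-2,5,5,8a-tetramethyl-1,2,4a,5,6,7,8,8a-octahydronaphthalen-1-yl]-3-methylpent-4-enoic acid
Product: 21 (3S)-5-[(1R,2R,4aS,8aS)-2-{[tert-butyl(dimethyl)silyl]oxy}-2,5,5,8a-tetramethyldecahydronaphthalen-1-yl]-3-methylpentanoic acid
Conditions: H2 (3 atm), PtO2, EtOAc, rt
Reagents that add atoms: none
Why: Heterogeneous hydrogenation of both disubstituted alkenes over platinum, chosen over palladium to limit double-bond migration toward C13 or C9 and allylic C–O hydrogenolysis; no stereocentre is formed.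

Step 14
Reactants: 21 (3S)-5-[(1R,2R,4aS,8aS)-2-{[tert-butyl(dimethyl)silyl]oxy}-2,5,5,8a-tetramethyldecahydronaphthalen-1-yl]-3-methylpentanoic acid
Product: 22 (3S)-5-[(1R,2R,4aS,8aS)-2-hydroxy-2,5,5,8a-tetramethyldecahydronaphthalen-1-yl]-3-methylpentanoic acid
Conditions: HF·pyridine, pyridine–THF, 0 °C → rt
Reagents that add atoms: none
Why: Fluoride cleavage of the tertiary silyl ether under buffered conditions that should not dehydrate the now saturated tertiary alcohol.

Step 15
Reactants: 22 (3S)-5-[(1R,2R,4aS,8aS)-2-hydroxy-2,5,5,8a-tetramethyldecahydronaphthalen-1-yl]-3-methylpentanoic acid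
Product: 23 (3S)-5-[(1R,2R,4aS,8aS)-2-(formyloxy)-2,5,5,8a-tetramethyldecahydronaphthalen-1-yl]-3-methylpentanoic acid
Conditions: acetic formic anhydride (excess), pyridine, 4-(dimethylamino)pyridine (cat.), CH2Cl2, −20 °C → rt; then H2O
Reagents that add atoms: acetic formic anhydride, CC(=O)OC=O
Why: O-Formylation of the tertiary alcohol by the small mixed anhydride, as used for tertiary terpene formates, with retention at C8, while the transient mixed anhydride at the carboxyl group is hydrolysed on aqueous work-up.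

**Compound list**

1 | 2-(2-bromoethyl)-2-methyl-1,3-dioxolane | CC1(CCBr)OCCO1 | starting material
2 | 1-phenyl-1H-tetrazole-5-thiol | Sc1nnnn1-c1ccccc1 | starting material
3 | 5-{[2-(2-methyl-1,3-dioxolan-2-yl)ethyl]sulfanyl}-1-phenyl-1H-tetrazole | CC1(CCSc2nnnn2-c2ccccc2)OCCO1 | intermediate
4 | 5-{[2-(2-methyl-1,3-dioxolan-2-yl)ethyl]sulfonyl}-1-phenyl-1H-tetrazole | CC1(CCS(=O)(=O)c2nnnn2-c2ccccc2)OCCO1 | intermediate
5 | 2,2-dimethylpent-4-enal | C=CCC(C)(C)C=O | starting material
6 | potassium salt of the α-sulfonyl carbanion of 4 | CC1(C[CH-]S(=O)(=O)c2nnnn2-c2ccccc2)OCCO1.[K+] | intermediate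
7 | 2-[(2E)-4,4-dimethylhepta-2,6-dien-1-yl]-2-methyl-1,3-dioxolane | C=CCC(C)(C)/C=C/CC1(C)OCCO1 | intermediate
8 | methyl 3-oxobutanoate | COC(=O)CC(C)=O | starting material
9 | methyl (2E)-3-{[(trifluoromethyl)sulfonyl]oxy}but-2-enoate | COC(=O)/C=C(\C)OS(=O)(=O)C(F)(F)F | intermediate
10 | 9-[(5E)-4,4-dimethyl-7-(2-methyl-1,3-dioxolan-2-yl)hept-5-en-1-yl]-9-borabicyclo[3.3.1]nonane | CC1(C/C=C/C(C)(C)CCCB2C3CCCC2CCC3)OCCO1 | intermediate
11 | methyl (2E,8E)-3,7,7-trimethyl-10-(2-methyl-1,3-dioxolan-2-yl)deca-2,8-dienoate | COC(=O)/C=C(\C)CCCC(C)(C)/C=C/CC1(C)OCCO1 | intermediate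
12 | methyl (2E,8E)-3,7,7-trimethyl-11-oxododeca-2,8-dienoate | COC(=O)/C=C(\C)CCCC(C)(C)/C=C/CC(C)=O | intermediate
13 | methyl (2E,8E,10Z)-11-{[tert-butyl(dimethyl)silyl]oxy}-3,7,7-trimethyldodeca-2,8,10-trienoate | COC(=O)/C=C(\C)CCCC(C)(C)/C=C/C=C(/C)O[Si](C)(C)C(C)(C)C | intermediate
14 | (2E,8E,10Z)-11-{[tert-butyl(dimethyl)silyl]oxy}-3,7,7-trimethyldodeca-2,8,10-trien-1-ol | OC/C=C(\C)CCCC(C)(C)/C=C/C=C(/C)O[Si](C)(C)C(C)(C)C | intermediate
15 | (2E,8E,10Z)-11-{[tert-butyl(dimethyl)silyl]oxy}-3,7,7-trimethyldodeca-2,8,10-trienal | O=C/C=C(\C)CCCC(C)(C)/C=C/C=C(/C)O[Si](C)(C)C(C)(C)C | intermediate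
16 | (1R,2R,4aS,8aS)-2-{[tert-butyl(dimethyl)silyl]oxy}-2,5,5,8a-tetramethyl-1,2,4a,5,6,7,8,8a-octahydronaphthalene-1-carbaldehyde | O=C[C@@H]1[C@@]2(C)CCCC(C)(C)[C@@H]2C=C[C@@]1(C)O[Si](C)(C)C(C)(C)C | intermediate
17 | (4R)-4-methyldihydrofuran-2(3H)-one | C[C@H]1COC(=O)C1 | starting material
18 | [(2R)-3-carboxy-2-methylpropyl](triphenyl)phosphonium bromide | C[C@@H](C[P+](c1ccccc1)(c1ccccc1)c1ccccc1)CC(=O)O.[Br-] | intermediate
19 | sodium (3R)-3-methyl-4-(triphenylphosphoranylidene)butanoate (ylide) | C[C@@H]([CH-][P+](c1ccccc1)(c1ccccc1)c1ccccc1)CC(=O)[O-].[Na+] | intermediate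
20 | (3R,4Z)-5-[(1R,2R,4aS,8aS)-2-{[tert-butyl(dimethyl)silyl]oxy}-2,5,5,8a-tetramethyl-1,2,4a,5,6,7,8,8a-octahydronaphthalen-1-yl]-3-methylpent-4-enoic acid | C[C@@H](/C=C\[C@@H]1[C@@]2(C)CCCC(C)(C)[C@@H]2C=C[C@@]1(C)O[Si](C)(C)C(C)(C)C)CC(=O)O | intermediate
21 | (3S)-5-[(1R,2R,4aS,8aS)-2-{[tert-butyl(dimethyl)silyl]oxy}-2,5,5,8a-tetramethyldecahydronaphthalen-1-yl]-3-methylpentanoic acid | C[C@@H](CC[C@@H]1[C@@]2(C)CCCC(C)(C)[C@@H]2CC[C@@]1(C)O[Si](C)(C)C(C)(C)C)CC(=O)O | intermediate
22 | (3S)-5-[(1R,2R,4aS,8aS)-2-hydroxy-2,5,5,8a-tetramethyldecahydronaphthalen-1-yl]-3-methylpentanoic acid (8α-hydroxylabdan-15-oic acid) | C[C@@H](CC[C@@H]1[C@@]2(C)CCCC(C)(C)[C@@H]2CC[C@@]1(C)O)CC(=O)O | intermediate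
23 | (3S)-5-[(1R,2R,4aS,8aS)-2-(formyloxy)-2,5,5,8a-tetramethyldecahydronaphthalen-1-yl]-3-methylpentanoic acid | C[C@@H](CC[C@@H]1[C@@]2(C)CCCC(C)(C)[C@@H]2CC[C@@]1(C)OC=O)CC(=O)O | target

**Step count**

Total: 15 steps. Longest linear sequence: 13 steps (steps 1–3, 5–10, 12–15).

**Steps most likely to fail**

Step 10. The catalyst may fail to discriminate the faces of the sluggish β,β-disubstituted enal, or the exo (cis-fused) pathway may compete. Any (10E)-enol ether carried over from step 7 would also cyclise to the C8 epimer. The fallback sets out from 15 and returns at 16. Thermal or Me2AlCl-promoted cyclisation (toluene, 110–140 °C, or CH2Cl2, −20 °C) would give 16 together with its mirror image, the enantiomeric aldehyde F1. NaBH4 reduction would give the primary alcohol F2 and its enantiomer F3. Esterification with (S)-O-methylmandelic acid (N,N'-dicyclohexylcarbodiimide, 4-(dimethylamino)pyridine) would give the diastereomeric esters, the wanted mandelate F4 and the unwanted mandelate F5, to be separated by chromatography or crystallisation. Cleavage of F4 with i-Bu2AlH would return F2, and Dess–Martin oxidation would return 16.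

Step 12. The basic ylide may deprotonate C9 of the hindered β-silyloxy aldehyde, with loss of silanolate, faster than it adds to the carbonyl group. The fallback sets out from 16 and returns at 21, and it builds C12–C13 by conjugate addition instead. Homologation of 16 with dimethyl (1-diazo-2-oxopropyl)phosphonate (K2CO3, MeOH) would give the terminal alkyne F6. Hydroboration with pinacolborane (Cp2Zr(H)Cl cat.) would give the (E)-alkenyl boronate F7. Addition of F7 to benzyl (E)-but-2-enoate with Rh(acac)(C2H4)2 and BINAP (ligand enantiomer chosen to deliver the 3R adduct) would give the benzyl ester F8. Hydrogenation over 10% Pd on carbon would saturate both alkenes, cleave the benzyl ester and give 21.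

Step 15. Acylation of the hindered tertiary alcohol may stay incomplete, and prolonged exposure to the acidic medium may dehydrate the C8 carbinol, while the free carboxyl group consumes reagent as a mixed anhydride. The fallback sets out from 22 and returns at 23. Benzylation (BnBr, Cs2CO3, DMF) would give the benzyl ester F9. Formylation of F9 (formic acid, N,N'-dicyclohexylcarbodiimide, 4-(dimethylamino)pyridine, or acetic formic anhydride) would give the formate benzyl ester F10. Hydrogenolysis (H2, 10% Pd on carbon, EtOAc), to which a saturated tertiary formate is inert, would give 23.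

**Further compounds**

F1 | step 10 | (1S,2S,4aR,8aR)-2-{[tert-butyl(dimethyl)silyl]oxy}-2,5,5,8a-tetramethyl-1,2,4a,5,6,7,8,8a-octahydronaphthalene-1-carbaldehyde (enantiomer of 16) | O=C[C@H]1[C@]2(C)CCCC(C)(C)[C@H]2C=C[C@]1(C)O[Si](C)(C)C(C)(C)C
F2 | step 10 | [(1S,2R,4aS,8aS)-2-{[tert-butyl(dimethyl)silyl]oxy}-2,5,5,8a-tetramethyl-1,2,4a,5,6,7,8,8a-octahydronaphthalen-1-yl]methanol | OC[C@@H]1[C@@]2(C)CCCC(C)(C)[C@@H]2C=C[C@@]1(C)O[Si](C)(C)C(C)(C)C
F3 | step 10 | [(1R,2S,4aR,8aR)-2-{[tert-butyl(dimethyl)silyl]oxy}-2,5,5,8a-tetramethyl-1,2,4a,5,6,7,8,8a-octahydronaphthalen-1-yl]methanol (enantiomer of F2) | OC[C@H]1[C@]2(C)CCCC(C)(C)[C@H]2C=C[C@]1(C)O[Si](C)(C)C(C)(C)C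
F4 | step 10 | (2S)-methoxy(phenyl)acetate of F2 | CO[C@H](C(=O)OC[C@@H]1[C@@]2(C)CCCC(C)(C)[C@@H]2C=C[C@@]1(C)O[Si](C)(C)C(C)(C)C)c1ccccc1
F5 | step 10 | (2S)-methoxy(phenyl)acetate of F3 | CO[C@H](C(=O)OC[C@H]1[C@]2(C)CCCC(C)(C)[C@H]2C=C[C@]1(C)O[Si](C)(C)C(C)(C)C)c1ccccc1
F6 | step 12 | tert-butyl{[(1R,2R,4aS,8aS)-1-ethynyl-2,5,5,8a-tetramethyl-1,2,4a,5,6,7,8,8a-octahydronaphthalen-2-yl]oxy}dimethylsilane | C#C[C@@H]1[C@@]2(C)CCCC(C)(C)[C@@H]2C=C[C@@]1(C)O[Si](C)(C)C(C)(C)C
F7 | step 12 | (E)-alkenyl pinacol boronate from F6 (boron on C12) | CC1(C)OB(OC1(C)C)/C=C/[C@@H]1[C@@]2(C)CCCC(C)(C)[C@@H]2C=C[C@@]1(C)O[Si](C)(C)C(C)(C)C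
F8 | step 12 | benzyl (3R,4E)-5-[(1R,2R,4aS,8aS)-2-{[tert-butyl(dimethyl)silyl]oxy}-2,5,5,8a-tetramethyl-1,2,4a,5,6,7,8,8a-octahydronaphthalen-1-yl]-3-methylpent-4-enoate | C[C@@H](/C=C/[C@@H]1[C@@]2(C)CCCC(C)(C)[C@@H]2C=C[C@@]1(C)O[Si](C)(C)C(C)(C)C)CC(=O)OCc1ccccc1
F9 | step 15 | benzyl (3S)-5-[(1R,2R,4aS,8aS)-2-hydroxy-2,5,5,8a-tetramethyldecahydronaphthalen-1-yl]-3-methylpentanoate | C[C@@H](CC[C@@H]1[C@@]2(C)CCCC(C)(C)[C@@H]2CC[C@@]1(C)O)CC(=O)OCc1ccccc1
F10 | step 15 | benzyl (3S)-5-[(1R,2R,4aS,8aS)-2-(formyloxy)-2,5,5,8a-tetramethyldecahydronaphthalen-1-yl]-3-methylpentanoate | C[C@@H](CC[C@@H]1[C@@]2(C)CCCC(C)(C)[C@@H]2CC[C@@]1(C)OC=O)CC(=O)OCc1ccccc1
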